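The route rests on cutting N21–C28 back to a nitrene tethered through a sulfamate on O5. O5 on C4 and the hydrogen on C28 lie on the same face of cyclopentene ring C (C28, C3, C4, C10, C11) and are 1,3-related across C3, so a rhodium nitrene can insert into the tertiary, allylic C28–H bond. In one operation this forms N21–C28, closes a six-membered oxathiazinane and creates the aza-quaternary centre with retention. The substrate is the C4 sulfamate of a tetrasubstituted cyclopentenol that already carries the C8 propanoate, the C12–C18 silyloxy lactone chain, the ketal-masked C26 ketone with its C22 chloride, and cis hydrogens on C3 and C28.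

Key step: step 25

Atom labels are positions in the target SMILES (1–28).

Design remarks:
- C22 is carried as a chloride, because an acyl protecting group there could not be removed beside the methyl ester and lactone E. C13–O is a TBDPS ether so that it survives aqueous acid.
- C3=C28 is hydrogenated before C10=C11 exists; a ring with both alkenes and a C4–H would be an isomerisation-prone cyclopentadienol.
- After the key step C4 needs net retention. Hydride cleavage at sulfur would also reduce the ester, lactone and ketone, and any opening at C4 inverts. Two inversions are therefore used: thiolate, then sulfonium displacement by the C6 ester.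
- The ketal is hydrolysed while N21 is still sulfonylated, since an α-ammonium ketal resists hydrolysis.
- Compounds 9–13 are mixtures of epimers at C10 and 23 at C11; both carbons become sp2 later, so the mixtures converge.
- Assumption: the (5S,1′R) aldol adduct 19 is the major isomer in step 13 and is purified there.

Step 1
Reactants: 1 2-ethylcyclopentane-1,3-dione
Product: 2 2-ethyl-3-(2-methylpropoxy)cyclopent-2-en-1-one
Conditions: i-BuOH, TsOH (cat.), PhH, reflux, Dean–Stark
Reagents that add atoms: 2-methylpropan-1-ol CC(C)CO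
Why: Acid-catalysed condensation of the cyclic 1,3-dione with the alcohol gives the vinylogous ester, with water removed azeotropically.

Step 2
Reactants: 3 3,4-dihydro-2H-pyran
Product: 4 4-(1,3-dithian-2-yl)butan-1-ol
Conditions: HS(CH2)3SH, BF3·OEt2 (cat.), CH2Cl2, 0 °C to rt
Reagents that add atoms: propane-1,3-dithiol SCCCS
Why: Lewis-acid dithioacetalisation of the cyclic enol ether (a masked 5-hydroxypentanal) opens the ring to the dithiane with a free primary alcohol.

Step 3
Reactants: 2 2-ethyl-3-(2-methylpropoxy)cyclopent-2-en-1-one; 4 4-(1,3-dithian-2-yl)butan-1-ol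
Product: 6 2-ethyl-3-[2-(4-hydroxybutyl)-1,3-dithian-2-yl]cyclopent-2-en-1-one, via carbinol adduct 5 (not isolated)
Conditions: 4, n-BuLi (2.1 equiv), THF, −30 °C; then 2, −30 to 0 °C; then 1 M HCl, rt
Reagents that add atoms: water O
Why: The Corey–Seebach dithiane anion (as its O,C-dianion, which cannot self-alkylate) adds 1,2 to the vinylogous ester, and acid hydrolysis transposes the enone (Stork–Danheiser), placing the masked acyl carbon C26 on C28.

Step 4
Reactants: 6 2-ethyl-3-[2-(4-hydroxybutyl)-1,3-dithian-2-yl]cyclopent-2-en-1-one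
Product: 7 3-[2-(4-chlorobutyl)-1,3-dithian-2-yl]-2-ethylcyclopent-2-en-1-one
Conditions: PPh3, CCl4, CH2Cl2, 40 °C
Reagents that add atoms: carbon tetrachloride ClC(Cl)(Cl)Cl
Why: Appel chlorination converts the primary alcohol into the C22 chloride, which stays inert until the N-alkylation in step 27.

Step 5
Reactants: 7 3-[2-(4-chlorobutyl)-1,3-dithian-2-yl]-2-ethylcyclopent-2-en-1-one
Product: 8 3-[2-(4-chlorobutyl)-1,3-dioxolan-2-yl]-2-ethylcyclopent-2-en-1-one
Conditions: PhI(O2CCF3)2, HOCH2CH2OH, MeCN, rt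
Reagents that add atoms: ethane-1,2-diol OCCO
Why: Oxidative dethioacetalisation with the hypervalent iodine reagent in the presence of the diol exchanges the dithiane directly for a dioxolane, which tolerates the later hydrogenation and nitrene steps.

Step 6
Reactants: 8 3-[2-(4-chlorobutyl)-1,3-dioxolan-2-yl]-2-ethylcyclopent-2-en-1-one
Product: 9 4-[2-(4-chlorobutyl)-1,3-dioxolan-2-yl]-3-ethyl-2-oxocyclopent-3-en-1-yl acetate (racemic)
Conditions: Mn(OAc)3·2H2O, PhH, reflux
Reagents that add atoms: manganese triacetate CC(=O)O[Mn](OC(C)=O)OC(C)=O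
Why: α′-Acetoxylation of the enone through its manganese enolate puts the oxygen on C10 that later fixes the position of the ring alkene.

Step 7
Reactants: 9 4-[2-(4-chlorobutyl)-1,3-dioxolan-2-yl]-3-ethyl-2-oxocyclopent-3-en-1-yl acetate
Product: 10 (2S)-4-[2-(4-chlorobutyl)-1,3-dioxolan-2-yl]-3-ethyl-2-hydroxycyclopent-3-en-1-yl acetate (both epimers at the acetate carbon)
Conditions: (S)-Me-CBS (0.2 equiv), catecholborane, toluene, −78 °C
Reagents that add atoms: none
Why: Corey–Bakshi–Shibata reduction treats the α-ethyl alkene side as the large group and sets C4 under catalyst control.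

Step 8
Reactants: 10 (2S)-4-[2-(4-chlorobutyl)-1,3-dioxolan-2-yl]-3-ethyl-2-hydroxycyclopent-3-en-1-yl acetate
Product: 11 (2S,3R,4R)-4-[2-(4-chlorobutyl)-1,3-dioxolan-2-yl]-3-ethyl-2-hydroxycyclopentyl acetate (both epimers at C1; ring hydrogens on C3 and C4 cis to OH)
Conditions: [Ir(cod)(PCy3)(py)]PF6 (10 mol%), H2 (1–4 atm), CH2Cl2, rt
Reagents that add atoms: none
Why: Hydroxyl-directed hydrogenation delivers both hydrogens to the tetrasubstituted alkene from the face of the C4 hydroxyl, setting C3 and C28 cis to each other and to O5.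

Step 9
Reactants: 11 (2S,3R,4R)-4-[2-(4-chlorobutyl)-1,3-dioxolan-2-yl]-3-ethyl-2-hydroxycyclopentyl acetate
Product: 12 (2S,3R,4R)-2-(tert-butyldimethylsilyloxy)-4-[2-(4-chlorobutyl)-1,3-dioxolan-2-yl]-3-ethylcyclopentyl acetate
Conditions: TBSOTf, 2,6-lutidine, CH2Cl2, −78 to 0 °C
Reagents that add atoms: tert-butyldimethylsilyl trifluoromethanesulfonate CC(C)(C)[Si](C)(C)OS(=O)(=O)C(F)(F)F
Why: Silylation protects the hindered C4 alcohol with a group that can later be removed beside the TBDPS ether.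

Step 10
Reactants: 12 (2S,3R,4R)-2-(tert-butyldimethylsilyloxy)-4-[2-(4-chlorobutyl)-1,3-dioxolan-2-yl]-3-ethylcyclopentyl acetate
Product: 13 (2S,3R,4R)-2-(tert-butyldimethylsilyloxy)-4-[2-(4-chlorobutyl)-1,3-dioxolan-2-yl]-3-ethylcyclopentan-1-ol (both epimers at C1)
Conditions: i-Bu2AlH, CH2Cl2, −78 °C; aq. KNaC4H4O6
Reagents that add atoms: none
Why: Reductive ester cleavage removes the acetate through an aluminium alkoxide, which avoids the 1,2-silyl migration that basic methanolysis could cause.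

Step 11
Reactants: 13 (2S,3R,4R)-2-(tert-butyldimethylsilyloxy)-4-[2-(4-chlorobutyl)-1,3-dioxolan-2-yl]-3-ethylcyclopentan-1-ol
Product: 14 (2S,3R,4R)-2-(tert-butyldimethylsilyloxy)-4-[2-(4-chlorobutyl)-1,3-dioxolan-2-yl]-3-ethylcyclopentan-1-one
Conditions: Dess–Martin periodinane, NaHCO3, CH2Cl2, rt
Reagents that add atoms: none
Why: Buffered Dess–Martin oxidation gives the C10 ketone as a single stereoisomer without epimerising the silyloxy-bearing carbon.

Step 12
Reactants: 15 3-methylfuran-2(5H)-one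
Product: 16 trimethyl[(3-methylfuran-2-yl)oxy]silane
Conditions: TMSOTf, Et3N, CH2Cl2, 0 °C
Reagents that add atoms: trimethylsilyl trifluoromethanesulfonate C[Si](C)(C)OS(=O)(=O)C(F)(F)F
Why: Soft enolisation and O-silylation of the butenolide give the aromatic 2-silyloxyfuran.

Step 13
Reactants: 16 trimethyl[(3-methylfuran-2-yl)oxy]silane; 17 2-(benzyloxy)acetaldehyde
Product: 19 (5S)-5-[(1R)-2-(benzyloxy)-1-hydroxyethyl]-3-methylfuran-2(5H)-one, via silyl ether 18 (not isolated)
Conditions: [Cu((S,S)-Ph-pybox)](SbF6)2 (10 mol%), CH2Cl2, −78 °C; then 1 M HCl, THF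
Reagents that add atoms: none
Why: Catalytic enantioselective vinylogous Mukaiyama aldol addition to the chelated alkoxy aldehyde should set C13 (R) and C14 (S) in the anti (erythro) sense.

Step 14
Reactants: 19 (5S)-5-[(1R)-2-(benzyloxy)-1-hydroxyethyl]-3-methylfuran-2(5H)-one
Product: 20 (5S)-5-[(1R)-2-(benzyloxy)-1-(tert-butyldiphenylsilyloxy)ethyl]-3-methylfuran-2(5H)-one
Conditions: TBDPSCl, imidazole, DMF, rt
Reagents that add atoms: tert-butyl(chloro)diphenylsilane CC(C)(C)[Si](Cl)(c1ccccc1)c1ccccc1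
Why: Silylation protects the C13 hydroxyl with an acid-stable group that also shields one face of the butenolide.

Step 15
Reactants: 20 (5S)-5-[(1R)-2-(benzyloxy)-1-(tert-butyldiphenylsilyloxy)ethyl]-3-methylfuran-2(5H)-one
Product: 21 (3S,5S)-5-[(1R)-1-(tert-butyldiphenylsilyloxy)-2-hydroxyethyl]-3-methyloxolan-2-one
Conditions: H2 (1 atm), Pd/C, EtOAc, rt
Reagents that add atoms: none
Why: Heterogeneous hydrogenation adds hydrogen to the butenolide anti to the bulky C14 substituent, giving the cis methyl lactone (C16 S), and hydrogenolyses the benzyl ether in the same operation.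

Step 16
Reactants: 21 (3S,5S)-5-[(1R)-1-(tert-butyldiphenylsilyloxy)-2-hydroxyethyl]-3-methyloxolan-2-one
Product: 22 (2R)-2-(tert-butyldiphenylsilyloxy)-2-[(2S,4S)-4-methyl-5-oxooxolan-2-yl]ethyl trifluoromethanesulfonate
Conditions: Tf2O, 2,6-lutidine, CH2Cl2, −78 °C; used at once
Reagents that add atoms: trifluoromethanesulfonic anhydride O=S(=O)(OS(=O)(=O)C(F)(F)F)C(F)(F)F
Why: O-Triflation turns the primary alcohol into an electrophile reactive enough for enolate alkylation at −78 °C.

Step 17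
Reactants: 14 (2S,3R,4R)-2-(tert-butyldimethylsilyloxy)-4-[2-(4-chlorobutyl)-1,3-dioxolan-2-yl]-3-ethylcyclopentan-1-one; 22 (2R)-2-(tert-butyldiphenylsilyloxy)-2-[(2S,4S)-4-methyl-5-oxooxolan-2-yl]ethyl trifluoromethanesulfonate
Product: 23 ketone 14 bearing at C11 the (2R)-2-(tert-butyldiphenylsilyloxy)-2-[(2S,4S)-4-methyl-5-oxooxolan-2-yl]ethyl chain (both epimers at C11)
Conditions: 14, LiN(i-Pr)2, THF, −78 °C; then 22, −78 to −40 °C
Reagents that add atoms: none
Why: The kinetic lithium enolate forms on the unsubstituted, non-oxygenated side of the α-silyloxy ketone and is alkylated by the primary triflate (SN2), forming C11–C12.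

Step 18
Reactants: 23 C11-alkylated ketone
Product: 24 enol triflate with C10(OTf)=C11, otherwise as 23 (C4 S, C3 R, C28 S)
Conditions: KN(SiMe3)2, THF, −78 °C; then PhNTf2
Reagents that add atoms: N-phenylbis(trifluoromethanesulfonimide) O=S(=O)(N(c1ccccc1)S(=O)(=O)C(F)(F)F)C(F)(F)F
Why: Enolisation again occurs away from the silyloxy-bearing carbon and O-triflation (enol triflate formation) fixes the tetrasubstituted alkene at C10=C11.

Step 19
Reactants: 25 (R)-4-benzyloxazolidin-2-one; 26 bromoacetyl bromide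
Product: 27 (R)-4-benzyl-3-(bromoacetyl)oxazolidin-2-one
Conditions: 25, n-BuLi, THF, −78 °C; then 26
Reagents that add atoms: none
Why: N-Acylation of the lithiated oxazolidinone gives the auxiliary-bearing two-carbon unit for C8 and C6.

Step 20
Reactants: 24 enol triflate; 27 (R)-4-benzyl-3-(bromoacetyl)oxazolidin-2-one
Product: 29 C10-acetyl imide, C10–CH2–C(=O)–oxazolidinone, otherwise as 24, via zinc enolate 28 (not isolated)
Conditions: 27, Zn, THF, rt; then 24, Pd(dba)2, Q-phos, THF, 50 °C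
Reagents that add atoms: none
Why: Negishi-type cross-coupling of the Reformatsky zinc enolate with the enol triflate forms the C10–C8 bond under neutral conditions that spare lactone, ketal and chloride.

Step 21
Reactants: 29 C10-acetyl imide
Product: 30 (R)-C8-methylated imide
Conditions: NaN(SiMe3)2, THF, −78 °C; then MeI
Reagents that add atoms: iodomethane CI
Why: Evans alkylation: the chelated Z-enolate of the β,γ-unsaturated imide is methylated at the α-carbon on the face opposite the benzyl group, setting C8 as R.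

Step 22
Reactants: 30 (R)-C8-methylated imide
Product: 31 methyl ester at C6 with C4–OTBS, otherwise as 33
Conditions: MeMgBr, MeOH, CH2Cl2, 0 °C
Reagents that add atoms: methanol CO
Why: Transesterification with magnesium methoxide cleaves the exocyclic imide carbonyl cold, which should leave the acidic C8 centre intact.

Step 23
Reactants: 31 methyl ester silyl ether
Product: 32 C4 alcohol, otherwise as 33
Conditions: HF·pyridine, THF/pyridine, 0 °C to rt
Reagents that add atoms: none
Why: Selective desilylation removes the secondary TBS ether while the TBDPS ether and dioxolane persist.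

Step 24
Reactants: 32 C4 alcohol
Product: 33 C4 sulfamate of the cyclopentenol (C3 R, C4 S, C8 R, C13 R, C14 S, C16 S, C28 S): methyl (R)-propanoate on C10, silyloxy lactone chain on C11, 2-(4-chlorobutyl)-1,3-dioxolan-2-yl on C28
Conditions: ClSO2NCO, HCO2H, MeCN, 0 °C to rt; then 32, DMA, 0 °C; product kept cold and used promptly
Reagents that add atoms: sulfamoyl chloride NS(=O)(=O)Cl
Why: O-Sulfamoylation with sulfamoyl chloride made in situ installs the nitrene precursor on O5 without touching a stereocentre.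

Step 25
Reactants: 33 C4 sulfamate
Product: 34 oxathiazinane bridging C4 and C28 (C3 R, C4 S, C8 R, C13 R, C14 S, C16 S, C28 R)
Conditions: Rh2(esp)2 (2 mol%), PhI(OAc)2, MgO, i-PrOAc, 40 °C
Reagents that add atoms: none
Why: PhI(OAc)2 converts the sulfamate NH2 into an iminoiodinane and the dirhodium tetracarboxylate turns this into a rhodium-bound nitrene, which inserts into the C28–H bond in a concerted, asynchronous way; the closest known reaction is the intramolecular C–H amination of sulfamate esters. The new N21–C28 bond closes the six-membered oxathiazinane (C4, O5, S, N21, C28, C3) by insertion at the γ carbon, the ring size sulfamates prefer, giving a bicycle bridged across ring C. C28 is the only new stereocentre and is set by retention: the hydrogen replaced is the one cis to O5, so N21 ends cis to O5 and trans to the C3 ethyl group. The step needs site selectivity among γ C–H bonds and against aziridination of C10=C11. C28–H is tertiary, allylic and held beside the nitrene by the cis tether, whereas C8–H is deactivated by its ester, C2–H is secondary and on the far face, and aziridination would require a strained fused five-membered ring. MgO removes acetic acid so that the allylic sulfamate does not ionise.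

Step 26
Reactants: 34 oxathiazinane ketal
Product: 35 oxathiazinane ketone (C26=O, chain ending in C22–Cl)
Conditions: 2 M HCl, THF, rt to 40 °C
Reagents that add atoms: water O
Why: Acid-catalysed ketal hydrolysis is done while N21 is a non-basic sulfamidate nitrogen, and the N–H oxathiazinane is the form least prone to substitution at C4.

Step 27
Reactants: 35 oxathiazinane ketone
Product: 36 N21-alkylated sulfamidate with ring A closed (azepan-3-one fused at N21 and C28)
Conditions: K2CO3, DMF, 50 °C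
Reagents that add atoms: none
Why: Intramolecular SN2 N-alkylation of the acidic sulfamidate N–H by the primary chloride closes the seven-membered ring (7-exo-tet) and makes the sulfamidate electrophilic at C4.

Step 28
Reactants: 36 N-alkyl sulfamidate
Product: 38 C4 methyl sulfide with free secondary amine N21–H (C4 R, sulfur trans to N21), via N-sulfamic acid 37 (not isolated)
Conditions: NaSMe, DMF, −20 to 0 °C; then 1 M HCl, THF, 40 °C; cold NaHCO3
Reagents that add atoms: sodium methanethiolate [Na+].[S-]C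
Why: SN2 opening of the N-alkyl cyclic sulfamidate at allylic C4 by thiolate (first inversion) should outrun participation of the neutral ester, and aqueous acid then hydrolyses the N-sulfamate.

Step 29
Reactants: 38 C4 methyl sulfide
Product: 40 lactone D closed (O5 cis to N21), amine N21–H, C13–OTBDPS, via sulfonium salt 39 (not isolated)
Conditions: TfOH (1 equiv), MeOTf, CH2Cl2, 0 to 35 °C; NaHCO3
Reagents that add atoms: none
Why: S-Methylation gives an allylic dimethylsulfonium, which the C6 ester carbonyl displaces from the opposite face with loss of its O-methyl group (dealkylative lactonisation by neighbouring-group participation); this second inversion restores the C4 configuration (S) and closes ring D.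

Step 30
Reactants: 40 silyl-protected amino bis-lactone
Product: 41 C13 alcohol
Conditions: HF·pyridine, THF, rt
Reagents that add atoms: none
Why: Fluoride-mediated desilylation frees the C13 hydroxyl under mildly acidic conditions that do not enolise lactone D.

Step 31
Reactants: 41 C13 alcohol
Product: 43 target, via mesylate 42 (not isolated)
Conditions: TfOH (1 equiv), Ms2O, pyridine, CH2Cl2, 0 °C; then i-Pr2NEt, 40 °C
Reagents that add atoms: none
Why: With N21 masked as its ammonium salt only oxygen is mesylated, and the freed amine then displaces the mesylate 5-exo-tet with inversion (SN2), giving C13 (S) and ring B.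

Compound list
1 | 2-ethylcyclopentane-1,3-dione | CCC1C(=O)CCC1=O | starting material
2 | 2-ethyl-3-(2-methylpropoxy)cyclopent-2-en-1-one | CCC1=C(OCC(C)C)CCC1=O | intermediate
3 | 3,4-dihydro-2H-pyran | C1=COCCC1 | starting material
4 | 4-(1,3-dithian-2-yl)butan-1-ol | OCCCCC1SCCCS1 | intermediate
5 | 2-ethyl-1-[2-(4-hydroxybutyl)-1,3-dithian-2-yl]-3-(2-methylpropoxy)cyclopent-2-en-1-ol (racemic) | CCC1=C(OCC(C)C)CCC1(O)C1(CCCCO)SCCCS1 | intermediate (not isolated)
6 | 2-ethyl-3-[2-(4-hydroxybutyl)-1,3-dithian-2-yl]cyclopent-2-en-1-one | CCC1=C(C2(CCCCO)SCCCS2)CCC1=O | intermediate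
7 | 3-[2-(4-chlorobutyl)-1,3-dithian-2-yl]-2-ethylcyclopent-2-en-1-one | CCC1=C(C2(CCCCCl)SCCCS2)CCC1=O | intermediate
8 | 3-[2-(4-chlorobutyl)-1,3-dioxolan-2-yl]-2-ethylcyclopent-2-en-1-one | CCC1=C(C2(CCCCCl)OCCO2)CCC1=O | intermediate
9 | 4-[2-(4-chlorobutyl)-1,3-dioxolan-2-yl]-3-ethyl-2-oxocyclopent-3-en-1-yl acetate (racemic) | CCC1=C(C2(CCCCCl)OCCO2)CC(OC(C)=O)C1=O | intermediate
10 | (2S)-4-[2-(4-chlorobutyl)-1,3-dioxolan-2-yl]-3-ethyl-2-hydroxycyclopent-3-en-1-yl acetate (C1 epimers) | CCC1=C(C2(CCCCCl)OCCO2)CC(OC(C)=O)[C@H]1O | intermediate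
11 | (2S,3R,4R)-4-[2-(4-chlorobutyl)-1,3-dioxolan-2-yl]-3-ethyl-2-hydroxycyclopentyl acetate (C1 epimers) | CC[C@H]1[C@H](O)C(OC(C)=O)C[C@H]1C1(CCCCCl)OCCO1 | intermediate
12 | (2S,3R,4R)-2-(tert-butyldimethylsilyloxy)-4-[2-(4-chlorobutyl)-1,3-dioxolan-2-yl]-3-ethylcyclopentyl acetate (C1 epimers) | CC[C@H]1[C@H](O[Si](C)(C)C(C)(C)C)C(OC(C)=O)C[C@H]1C1(CCCCCl)OCCO1 | intermediate
13 | (2S,3R,4R)-2-(tert-butyldimethylsilyloxy)-4-[2-(4-chlorobutyl)-1,3-dioxolan-2-yl]-3-ethylcyclopentan-1-ol (C1 epimers) | CC[C@H]1[C@H](O[Si](C)(C)C(C)(C)C)C(O)C[C@H]1C1(CCCCCl)OCCO1 | intermediate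
14 | (2S,3R,4R)-2-(tert-butyldimethylsilyloxy)-4-[2-(4-chlorobutyl)-1,3-dioxolan-2-yl]-3-ethylcyclopentan-1-one | CC[C@H]1[C@H](O[Si](C)(C)C(C)(C)C)C(=O)C[C@H]1C1(CCCCCl)OCCO1 | intermediate
15 | 3-methylfuran-2(5H)-one | CC1=CCOC1=O | starting material
16 | trimethyl[(3-methylfuran-2-yl)oxy]silane | Cc1ccoc1O[Si](C)(C)C | intermediate
17 | 2-(benzyloxy)acetaldehyde | O=CCOCc1ccccc1 | starting material
18 | (5S)-5-[(1R)-2-(benzyloxy)-1-(trimethylsilyloxy)ethyl]-3-methylfuran-2(5H)-one | c1ccccc1COC[C@@H](O[Si](C)(C)C)[C@@H]1C=C(C)C(=O)O1 | intermediate (not isolated)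
19 | (5S)-5-[(1R)-2-(benzyloxy)-1-hydroxyethyl]-3-methylfuran-2(5H)-one | c1ccccc1COC[C@@H](O)[C@@H]1C=C(C)C(=O)O1 | intermediate
20 | (5S)-5-[(1R)-2-(benzyloxy)-1-(tert-butyldiphenylsilyloxy)ethyl]-3-methylfuran-2(5H)-one | c1ccccc1COC[C@@H](O[Si](c1ccccc1)(c1ccccc1)C(C)(C)C)[C@@H]1C=C(C)C(=O)O1 | intermediate
21 | (3S,5S)-5-[(1R)-1-(tert-butyldiphenylsilyloxy)-2-hydroxyethyl]-3-methyloxolan-2-one | OC[C@@H](O[Si](c1ccccc1)(c1ccccc1)C(C)(C)C)[C@@H]1C[C@H](C)C(=O)O1 | intermediate
22 | (2R)-2-(tert-butyldiphenylsilyloxy)-2-[(2S,4S)-4-methyl-5-oxooxolan-2-yl]ethyl trifluoromethanesulfonate | FC(F)(F)S(=O)(=O)OC[C@@H](O[Si](c1ccccc1)(c1ccccc1)C(C)(C)C)[C@@H]1C[C@H](C)C(=O)O1 | intermediate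
23 | C11-alkylated ketone (C11 epimers) | CC[C@H]1[C@H](O[Si](C)(C)C(C)(C)C)C(=O)C(C[C@@H](O[Si](c2ccccc2)(c2ccccc2)C(C)(C)C)[C@@H]2C[C@H](C)C(=O)O2)[C@H]1C1(CCCCCl)OCCO1 | intermediate
24 | C10 enol triflate | CC[C@H]1[C@H](O[Si](C)(C)C(C)(C)C)C(OS(=O)(=O)C(F)(F)F)=C(C[C@@H](O[Si](c2ccccc2)(c2ccccc2)C(C)(C)C)[C@@H]2C[C@H](C)C(=O)O2)[C@H]1C1(CCCCCl)OCCO1 | intermediate
25 | (R)-4-benzyloxazolidin-2-one | O=C1N[C@H](Cc2ccccc2)CO1 | starting material
26 | bromoacetyl bromide | BrCC(Br)=O | starting material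
27 | (R)-4-benzyl-3-(bromoacetyl)oxazolidin-2-one | O=C(CBr)N1[C@H](Cc2ccccc2)COC1=O | intermediate
28 | bromozinc enolate (Reformatsky reagent) of 27 | Br[Zn]CC(=O)N1[C@H](Cc2ccccc2)COC1=O | intermediate (not isolated)
29 | C10-acetyl imide | CC[C@H]1[C@H](O[Si](C)(C)C(C)(C)C)C(CC(=O)N2[C@H](Cc3ccccc3)COC2=O)=C(C[C@@H](O[Si](c2ccccc2)(c2ccccc2)C(C)(C)C)[C@@H]2C[C@H](C)C(=O)O2)[C@H]1C1(CCCCCl)OCCO1 | intermediate
30 | (R)-C8-methylated imide | CC[C@H]1[C@H](O[Si](C)(C)C(C)(C)C)C([C@@H](C)C(=O)N2[C@H](Cc3ccccc3)COC2=O)=C(C[C@@H](O[Si](c2ccccc2)(c2ccccc2)C(C)(C)C)[C@@H]2C[C@H](C)C(=O)O2)[C@H]1C1(CCCCCl)OCCO1 | intermediate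
31 | C6 methyl ester, C4–OTBS | CC[C@H]1[C@H](O[Si](C)(C)C(C)(C)C)C([C@@H](C)C(=O)OC)=C(C[C@@H](O[Si](c2ccccc2)(c2ccccc2)C(C)(C)C)[C@@H]2C[C@H](C)C(=O)O2)[C@H]1C1(CCCCCl)OCCO1 | intermediate
32 | C4 alcohol | CC[C@H]1[C@H](O)C([C@@H](C)C(=O)OC)=C(C[C@@H](O[Si](c2ccccc2)(c2ccccc2)C(C)(C)C)[C@@H]2C[C@H](C)C(=O)O2)[C@H]1C1(CCCCCl)OCCO1 | intermediate
33 | C4 sulfamate (key-step substrate; 3R,4S,8R,13R,14S,16S,28S) | CC[C@H]1[C@H](OS(N)(=O)=O)C([C@@H](C)C(=O)OC)=C(C[C@@H](O[Si](c2ccccc2)(c2ccccc2)C(C)(C)C)[C@@H]2C[C@H](C)C(=O)O2)[C@H]1C1(CCCCCl)OCCO1 | intermediate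
34 | oxathiazinane with N21 on quaternary C28 (3R,4S,8R,13R,14S,16S,28R) | CC[C@H]1[C@@H]2OS(=O)(=O)N[C@@]1(C3(CCCCCl)OCCO3)C(C[C@@H](O[Si](c3ccccc3)(c3ccccc3)C(C)(C)C)[C@@H]3C[C@H](C)C(=O)O3)=C2[C@@H](C)C(=O)OC | intermediate
35 | oxathiazinane C26 ketone | CC[C@H]1[C@@H]2OS(=O)(=O)N[C@@]1(C(=O)CCCCCl)C(C[C@@H](O[Si](c3ccccc3)(c3ccccc3)C(C)(C)C)[C@@H]3C[C@H](C)C(=O)O3)=C2[C@@H](C)C(=O)OC | intermediate
36 | N21-alkylated sulfamidate, ring A closed | CC[C@H]1[C@@H]2OS(=O)(=O)N3CCCCC(=O)[C@]13C(C[C@@H](O[Si](c4ccccc4)(c4ccccc4)C(C)(C)C)[C@@H]4C[C@H](C)C(=O)O4)=C2[C@@H](C)C(=O)OC | intermediate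
37 | N-sulfamic acid of the C4 methyl sulfide | CC[C@H]1[C@@H](SC)C([C@@H](C)C(=O)OC)=C(C[C@@H](O[Si](c2ccccc2)(c2ccccc2)C(C)(C)C)[C@@H]2C[C@H](C)C(=O)O2)[C@]12N(S(=O)(=O)O)CCCCC2=O | intermediate (not isolated)
38 | C4 methyl sulfide, N21–H amine (C4 R) | CC[C@H]1[C@@H](SC)C([C@@H](C)C(=O)OC)=C(C[C@@H](O[Si](c2ccccc2)(c2ccccc2)C(C)(C)C)[C@@H]2C[C@H](C)C(=O)O2)[C@]12NCCCCC2=O | intermediate
39 | C4 dimethylsulfonium ammonium bis(triflate) | CC[C@H]1[C@@H]([S+](C)C)C([C@@H](C)C(=O)OC)=C(C[C@@H](O[Si](c2ccccc2)(c2ccccc2)C(C)(C)C)[C@@H]2C[C@H](C)C(=O)O2)[C@]12[NH2+]CCCCC2=O.[O-]S(=O)(=O)C(F)(F)F.[O-]S(=O)(=O)C(F)(F)F | intermediate (not isolated)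
40 | amino bis-lactone, rings A, C, D and E, C13–OTBDPS | CC[C@H]1[C@@H]2OC(=O)[C@H](C)C2=C(C[C@@H](O[Si](c3ccccc3)(c3ccccc3)C(C)(C)C)[C@@H]3C[C@H](C)C(=O)O3)[C@]14NCCCCC4=O | intermediate
41 | C13 alcohol | CC[C@H]1[C@@H]2OC(=O)[C@H](C)C2=C(C[C@@H](O)[C@@H]3C[C@H](C)C(=O)O3)[C@]14NCCCCC4=O | intermediate
42 | C13 mesylate | CC[C@H]1[C@@H]2OC(=O)[C@H](C)C2=C(C[C@@H](OS(C)(=O)=O)[C@@H]3C[C@H](C)C(=O)O3)[C@]14NCCCCC4=O | intermediate (not isolated)
43 | CNP0315436.2 (3R,4S,8R,13S,14S,16S,28R) | CC[C@H]1[C@@H]2OC(=O)[C@H](C)C2=C2C[C@@H]([C@@H]3C[C@H](C)C(=O)O3)N3CCCCC(=O)[C@]213 | target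

Total step count: 31. Longest linear sequence: 24 steps (1 to 43 through steps 1, 3–11, 17, 18 and 20–31).

Steps most likely to fail

1. Step 25. The nitrene may be diverted to C8–H or C2–H, or the allylic sulfamate may ionise with capture by the neighbouring ester before insertion. Fallback: starting from 33, N-chlorination with t-BuOCl gives the N-chlorosulfamate F1. Irradiation with blue light in benzene triggers 1,6-hydrogen-atom transfer from C28–H to the sulfamyl radical and chlorine transfer, giving the C28 chloride F2. AgOTf with 2,6-lutidine then closes N21–C28 from the only face the tether allows, and the route is rejoined at 34.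

2. Step 29. If the allylic sulfonium ionises before the weakly nucleophilic ester carbonyl attacks, facial control at C4 is lost, and slow demethylation may stall the closure. Fallback: starting from 38, LiOH in aqueous THF at 0 °C followed by acidification to pH 3 (lactone E re-closes) gives the carboxylic acid F3. Protonation of N21 with TfOH and S-methylation with MeOTf give the sulfonium acid F4. NaHCO3 then lets the carboxylate displace dimethyl sulfide with inversion, and the route is rejoined at 40.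

3. Step 20. Oxidative addition or transmetalation may stall at the crowded tetrasubstituted triflate with the bulky imide zinc enolate. Fallback: starting from 24, Negishi coupling with the Reformatsky reagent made from methyl 2-bromopropanoate and Zn (Pd(dba)2, Q-phos, THF) forms C10–C8 without an auxiliary. It gives 31 together with its C8 epimer F5; the two are separated on silica, F5 is re-equilibrated with DBU and recycled, and the route is rejoined at 31.

Further compounds
F1 | step 25 | N-chlorosulfamate of 33 | CC[C@H]1[C@H](OS(=O)(=O)NCl)C([C@@H](C)C(=O)OC)=C(C[C@@H](O[Si](c2ccccc2)(c2ccccc2)C(C)(C)C)[C@@H]2C[C@H](C)C(=O)O2)[C@H]1C1(CCCCCl)OCCO1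
F2 | step 25 | C28 chloride of sulfamate 33 (C28 undefined) | CC[C@H]1[C@H](OS(N)(=O)=O)C([C@@H](C)C(=O)OC)=C(C[C@@H](O[Si](c2ccccc2)(c2ccccc2)C(C)(C)C)[C@@H]2C[C@H](C)C(=O)O2)C1(Cl)C1(CCCCCl)OCCO1
F3 | step 29 | C6 carboxylic acid of sulfide 38 | CC[C@H]1[C@@H](SC)C([C@@H](C)C(=O)O)=C(C[C@@H](O[Si](c2ccccc2)(c2ccccc2)C(C)(C)C)[C@@H]2C[C@H](C)C(=O)O2)[C@]12NCCCCC2=O
F4 | step 29 | dimethylsulfonium ammonium bis(triflate) of acid F3 | CC[C@H]1[C@@H]([S+](C)C)C([C@@H](C)C(=O)O)=C(C[C@@H](O[Si](c2ccccc2)(c2ccccc2)C(C)(C)C)[C@@H]2C[C@H](C)C(=O)O2)[C@]12[NH2+]CCCCC2=O.[O-]S(=O)(=O)C(F)(F)F.[O-]S(=O)(=O)C(F)(F)F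
F5 | step 20 | C8 epimer of 31 | CC[C@H]1[C@H](O[Si](C)(C)C(C)(C)C)C([C@H](C)C(=O)OC)=C(C[C@@H](O[Si](c2ccccc2)(c2ccccc2)C(C)(C)C)[C@@H]2C[C@H](C)C(=O)O2)[C@H]1C1(CCCCCl)OCCO1
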